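**Strategy.** The route rests on cutting the dihydropyran ring of the chroman between C4 and C3 and between O1 and C2. Both bonds are made at once by an enantioselective inverse-electron-demand oxa-Diels–Alder reaction of an o-quinone methide (heterodiene O1=C8a–C4a=C4, released from a salicyl alcohol) with 2-methylprop-1-enylboronic acid pinacol ester. The gem-dimethyl carbon C2 directs the regiochemistry, and the C3–B bond is then oxidised with retention to the C3 hydroxyl. The precursor is a 4-hydroxy-3-(hydroxymethyl)benzaldehyde that already carries the C8 oxygen and the C6 formyl group. An acid-mediated Claisen–Schmidt condensation with 2,4-dihydroxyacetophenone completes the chalcone.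

Key step: step 3

Remark: chroman numbering (O1, C2, C3, C4, C4a, C5 to C8, C8a) is used for the target and its precursors; the single stereocentre C3 of the target is (S).

**Step 1**
Reactants: 1 3,4-dihydroxybenzaldehyde
Product: 2 4-hydroxy-3-(methoxymethoxy)benzaldehyde
Conditions: NaH (2.1 equiv), DMF, 0 °C; MOMCl (1.0 equiv), 0 °C to rt; aq. HCl to pH 5
Reagents that add atoms: chloromethyl methyl ether (MOMCl), COCCl
Why: Williamson-type O-alkylation of the dianion, in which the 3-phenoxide is not conjugated to the formyl group, is therefore the more nucleophilic oxygen and should take the single equivalent of MOMCl, leaving the para oxygen free.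

**Step 2**
Reactants: 2 4-hydroxy-3-(methoxymethoxy)benzaldehyde
Product: 3 4-hydroxy-3-(hydroxymethyl)-5-(methoxymethoxy)benzaldehyde
Conditions: 37% aq. HCHO (3 equiv), NaOH (1.1 equiv), H2O, rt; AcOH to pH 6
Reagents that add atoms: formaldehyde, C=O
Why: Lederer–Manasse ortho-hydroxymethylation, in which the phenoxide adds formaldehyde at its only free ortho position (para is blocked by the formyl group, the other ortho position by the MOM ether) and the p-formylphenoxide, a vinylogous carboxylate, should resist Cannizzaro reduction.

**Step 3**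
Reactants: 3 4-hydroxy-3-(hydroxymethyl)-5-(methoxymethoxy)benzaldehyde; 4 isobutenylboronic acid pinacol ester (4,4,5,5-tetramethyl-2-(2-methylprop-1-en-1-yl)-1,3,2-dioxaborolane)
Product: 7 (3S)-3-hydroxy-8-(methoxymethoxy)-2,2-dimethyl-3,4-dihydro-2H-chromene-6-carbaldehyde, via o-quinone methide 5 (not isolated), via chromanyl boronate 6 (not isolated)
Conditions: 4 (3 equiv), chiral imidodiphosphorimidate acid HN[P(=NSO2CF3)(O2Ar*)]2 (O2Ar* = 3,3'-bis[3,5-bis(trifluoromethyl)phenyl]-1,1'-binaphthalene-2,2'-diolate, 5 mol%), 5 Å MS, CHCl3, 0 °C to rt, slow addition of 3; then THF/H2O, NaBO3·4H2O (6 equiv), rt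
Reagents that add atoms: NaBO3·4H2O (sodium perborate tetrahydrate), [Na+].[Na+].O[B-]1(O)OO[B-](O)(O)OO1
Why: Proposed new method: the chiral acid dehydrates 3 to the o-quinone methide 5, whose heterodiene O1=C8a–C4a=C4 adds across the C3=C2 bond of 4 in an asynchronous inverse-electron-demand oxa-Diels–Alder reaction, so that the dihydropyran ring closes in a [4+2] mode with C4–C3 formed slightly ahead of O1–C2. The closest known reaction types are the chiral Brønsted acid-catalysed [4+2] cycloadditions of in situ generated o-quinone methides with unactivated alkenes and the thermal o-quinone methide cycloadditions with trisubstituted alkenes that give 2,2-dimethylchromans; an alkenylboronate as 2π partner and enantiocontrol over a methide-unsubstituted o-quinone methide have not been shown. The regioselectivity that the step needs is secured by the substrate: attack of the electrophilic methide carbon C4 on the boron-bearing CH places the developing positive charge on the tertiary carbon C2, where it is stabilised by the two methyl groups and by hyperconjugation with the C–B bond, and O1 then closes on C2. The new stereocentre C3 is controlled by the catalyst, whose confined chiral anion should stay hydrogen-bonded to O1 (and to the neighbouring C8 oxygen) of the protonated o-quinone methide and leave one enantiotopic face of the alkene open; the antipode of the acid that delivers (S)-6 is chosen after a first run with either antipode. Slow release of 5 by the catalytic acid, an excess of 4 and the non-nucleophilic counter-anion should hold back o-quinone methide oligomerisation and loss of boron from the cationic intermediate. Perborate then oxidises the secondary C–B bond in the same flask by 1,2-shift of C3 from boron to oxygen with retention, so that (S)-6 should give (S)-7.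

**Step 4**
Reactants: 7 (3S)-3-hydroxy-8-(methoxymethoxy)-2,2-dimethyl-3,4-dihydro-2H-chromene-6-carbaldehyde; 8 1-(2,4-dihydroxyphenyl)ethanone
Product: 11 (E)-1-(2,4-dihydroxyphenyl)-3-[(3S)-3,8-dihydroxy-2,2-dimethyl-3,4-dihydro-2H-chromen-6-yl]prop-2-en-1-one, via chromandiol aldehyde 9 (not isolated), via aldol adduct 10 (not isolated)
Conditions: HCl (1.25 M in EtOH), rt
Reagents that add atoms: none
Why: Acid-mediated Claisen–Schmidt (crossed aldol) condensation, a protocol used for unprotected polyhydroxychalcones, in which the enol of 8 adds to the protonated aldehyde and dehydration should give the conjugated (E)-enone, while HCl/EtOH removes the MOM acetal by transacetalisation and the C3 stereocentre is not involved.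

**Compound list**
1 | 3,4-dihydroxybenzaldehyde | O=Cc1ccc(O)c(O)c1 | starting material
2 | 4-hydroxy-3-(methoxymethoxy)benzaldehyde | COCOc1cc(C=O)ccc1O | intermediate
3 | 4-hydroxy-3-(hydroxymethyl)-5-(methoxymethoxy)benzaldehyde | COCOc1cc(C=O)cc(CO)c1O | intermediate
4 | 4,4,5,5-tetramethyl-2-(2-methylprop-1-en-1-yl)-1,3,2-dioxaborolane | CC(C)=CB1OC(C)(C)C(C)(C)O1 | starting material
5 | 5-(methoxymethoxy)-3-methylidene-4-oxocyclohexa-1,5-diene-1-carbaldehyde (o-quinone methide) | C=C1C=C(C=O)C=C(OCOC)C1=O | intermediate
6 | (3S)-8-(methoxymethoxy)-2,2-dimethyl-3-(4,4,5,5-tetramethyl-1,3,2-dioxaborolan-2-yl)-3,4-dihydro-2H-chromene-6-carbaldehyde | CC1(C)Oc2c(OCOC)cc(C=O)cc2C[C@@H]1B1OC(C)(C)C(C)(C)O1 | intermediate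
7 | (3S)-3-hydroxy-8-(methoxymethoxy)-2,2-dimethyl-3,4-dihydro-2H-chromene-6-carbaldehyde | CC1(C)Oc2c(OCOC)cc(C=O)cc2C[C@@H]1O | intermediate
8 | 1-(2,4-dihydroxyphenyl)ethanone | CC(=O)c1ccc(O)cc1O | starting material
9 | (3S)-3,8-dihydroxy-2,2-dimethyl-3,4-dihydro-2H-chromene-6-carbaldehyde | CC1(C)Oc2c(O)cc(C=O)cc2C[C@@H]1O | intermediate
10 | 1-(2,4-dihydroxyphenyl)-3-[(3S)-3,8-dihydroxy-2,2-dimethyl-3,4-dihydro-2H-chromen-6-yl]-3-hydroxypropan-1-one (both epimers at the new carbinol carbon) | CC1(C)Oc2c(O)cc(C(O)CC(=O)c3ccc(O)cc3O)cc2C[C@@H]1O | intermediate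
11 | (E)-1-(2,4-dihydroxyphenyl)-3-[(3S)-3,8-dihydroxy-2,2-dimethyl-3,4-dihydro-2H-chromen-6-yl]prop-2-en-1-one | CC1(C)Oc2c(O)cc(/C=C/C(=O)c3ccc(O)cc3O)cc2C[C@@H]1O | target

Total step count: 4. Longest linear sequence: 4 steps (1 → 2 → 3 → 7 → 11).

**Steps most likely to fail**

1. Step 3 (Proposed new method). What may go wrong: insufficient enantiofacial discrimination of the boron-bearing alkene, because C3 is the only stereocentre and is created at a carbon that is not itself bound to the catalyst. Oligomerisation of the methide-unsubstituted o-quinone methide, reversible acetal formation between the salicyl alcohol and formyl groups of two molecules, and loss of boron from the cationic intermediate are further risks. Fallback with known chemistry, setting out from 2 and coming back at 7: O-alkylation of 2 with 3-chloro-3-methylbut-1-yne (DBU, CuCl2 cat., MeCN, 0 °C) should give 3-(methoxymethoxy)-4-[(2-methylbut-3-yn-2-yl)oxy]benzaldehyde F1. Heating in xylene (aromatic Claisen rearrangement, 1,5-hydrogen shift, oxa-6π-electrocyclisation) should give 8-(methoxymethoxy)-2,2-dimethyl-2H-chromene-6-carbaldehyde F2. Jacobsen–Katsuki epoxidation (NaOCl, 4-phenylpyridine N-oxide, CH2Cl2, 0 °C) with (S,S)-[N,N'-bis(3,5-di-tert-butylsalicylidene)cyclohexane-1,2-diaminato]MnCl, a chloride complex of trivalent manganese, should give (3S,4S)-3,4-epoxy-8-(methoxymethoxy)-2,2-dimethylchroman-6-carbaldehyde F3. Hydrogenolysis of the benzylic C4–O bond (H2, 1 atm, Pd/C, EtOAc, stopped when F3 is consumed so that the formyl group is kept) should give 7.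

2. Step 4. What may go wrong: incomplete condensation between an electron-rich aldehyde and a hydrogen-bonded ketone, and acid-induced cyclisation of the 2'-hydroxychalcone to the flavanone during the long exposure to HCl. Fallback, setting out from 8 and coming back at 11: selective protection of the non-chelated 4-OH (MOMCl, K2CO3, acetone, rt) should give 1-[2-hydroxy-4-(methoxymethoxy)phenyl]ethanone F4. Base-mediated Claisen–Schmidt condensation of F4 with 7 (KOH, EtOH/H2O, rt) should give (E)-3-[(3S)-3-hydroxy-8-(methoxymethoxy)-2,2-dimethylchroman-6-yl]-1-[2-hydroxy-4-(methoxymethoxy)phenyl]prop-2-en-1-one F5. Brief treatment with catalytic HCl in MeOH at rt should remove both MOM groups and give 11.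

3. Step 1. What may go wrong: poor discrimination between the two phenolic oxygens, leading to alkylation at the para oxygen or at both. Fallback, setting out from 1 and coming back at 2: benzylation under weakly basic conditions (BnBr, NaHCO3, NaI, DMF, 40 °C), which takes the more acidic para hydroxyl, should give 4-(benzyloxy)-3-hydroxybenzaldehyde F6. MOM protection of the remaining hydroxyl (MOMCl, iPr2NEt, CH2Cl2) should give 4-(benzyloxy)-3-(methoxymethoxy)benzaldehyde F7. Hydrogenolysis of the benzyl ether (H2, 1 atm, Pd/C, EtOAc, rt) should give 2.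

**Further compounds**
F1 | step 3 | 3-(methoxymethoxy)-4-[(2-methylbut-3-yn-2-yl)oxy]benzaldehyde | COCOc1cc(C=O)ccc1OC(C)(C)C#C
F2 | step 3 | 8-(methoxymethoxy)-2,2-dimethyl-2H-chromene-6-carbaldehyde | CC1(C)C=Cc2cc(C=O)cc(OCOC)c2O1
F3 | step 3 | (3S,4S)-3,4-epoxy-8-(methoxymethoxy)-2,2-dimethylchroman-6-carbaldehyde | CC1(C)Oc2c(OCOC)cc(C=O)cc2[C@@H]3O[C@H]13
F4 | step 4 | 1-[2-hydroxy-4-(methoxymethoxy)phenyl]ethanone | CC(=O)c1ccc(OCOC)cc1O
F5 | step 4 | (E)-3-[(3S)-3-hydroxy-8-(methoxymethoxy)-2,2-dimethylchroman-6-yl]-1-[2-hydroxy-4-(methoxymethoxy)phenyl]prop-2-en-1-one | CC1(C)Oc2c(OCOC)cc(/C=C/C(=O)c3ccc(OCOC)cc3O)cc2C[C@@H]1O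
F6 | step 1 | 4-(benzyloxy)-3-hydroxybenzaldehyde | O=Cc1ccc(OCc2ccccc2)c(O)c1
F7 | step 1 | 4-(benzyloxy)-3-(methoxymethoxy)benzaldehyde | COCOc1cc(C=O)ccc1OCc1ccccc1
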